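**Retrosynthetic overview**

- The strategy rests on this feature: on the tetralin ring (C1–C4, C4a, C8a) the exocyclic carbon C9 on C2 is cis to the exocyclic carbon C10 on C3, and C1 is a diarylmethine carbon. C9 can therefore be handed from the oxygen on C10 to C2 of a C1=C2 styrene, and C1 is then closed with hydrogen.
- Disconnections, backwards: two O–CH3 bonds; C9–Si to C9–OH (Tamao oxidation); C2–C9 and C1–H (silicon-tethered radical cyclisation); O–Si (tether); C1–aryl (Suzuki coupling of an enol triflate); C1–C8a (Friedel–Crafts acylation); the C3 stereocentre (asymmetric hydrogenation of a Stobbe half ester).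
- Ring order: the carbocyclic tetralin ring is closed first by Friedel–Crafts acylation; the temporary 1,2-oxasilinane ring is closed in the key step and opened again by oxidation.
- The ester is reduced before the Suzuki coupling, so that C3 is never the α-carbon of an allylic ester under basic conditions.

Key step: step 8

Atom labels C1–C4, C9 and C10 in the text are those of the target tetralin; compound names use their own locants.
Assumption: the (S,S) hand of Et-DuPhos is taken to give the (R)-acid in step 2; if the sense of induction proves opposite, the (R,R) ligand is used and nothing else changes.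

**Step 1**
Reactants: 1 3,4-dimethoxybenzaldehyde; 2 dimethyl succinate
Product: 4 (E)-4-(3,4-dimethoxyphenyl)-3-(methoxycarbonyl)but-3-enoic acid, via paraconic ester lactone 3 (not isolated)
Conditions: NaOMe, MeOH, reflux; then aq HCl
Reagents that add atoms: none
Why: Stobbe condensation, in which the succinate enolate adds to the aldehyde, the alkoxide closes lactone 3 and base-induced E1cB opening gives the alkylidene half ester, the E isomer being favoured because the aryl group avoids the ester.

**Step 2**
Reactants: 4 (E)-4-(3,4-dimethoxyphenyl)-3-(methoxycarbonyl)but-3-enoic acid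
Product: 5 (3R)-4-(3,4-dimethoxyphenyl)-3-(methoxycarbonyl)butanoic acid
Conditions: H2 (5 bar), [Rh(COD)((S,S)-Et-DuPhos)]BF4 (1 mol %), NaOMe (0.1 equiv), MeOH, 25 °C
Reagents that add atoms: none
Why: Asymmetric hydrogenation of an itaconate-type half ester, in which the carboxylate and the alkene chelate monovalent rhodium and the chiral bisphospholane fixes the face of hydrogen delivery, setting C3 as R.

**Step 3**
Reactants: 5 (3R)-4-(3,4-dimethoxyphenyl)-3-(methoxycarbonyl)butanoic acid
Product: 6 methyl (2R)-6,7-dimethoxy-4-oxo-1,2,3,4-tetrahydronaphthalene-2-carboxylate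
Conditions: P2O5/MeSO3H (1:10 w/w), 25 °C
Reagents that add atoms: none
Why: Intramolecular Friedel–Crafts acylation by the free acid arm closes the six-membered ring at the arene position para to a methoxy group, and the stereocentre is not involved.

**Step 4**
Reactants: 6 methyl (2R)-6,7-dimethoxy-4-oxo-1,2,3,4-tetrahydronaphthalene-2-carboxylate
Product: 7 methyl (2R)-6,7-dimethoxy-4-(trifluoromethanesulfonyloxy)-1,2-dihydronaphthalene-2-carboxylate
Conditions: Tf2O, 2,6-di-tert-butyl-4-methylpyridine, CH2Cl2, 0 °C to rt; aq NaHCO3 wash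
Reagents that add atoms: trifluoromethanesulfonic anhydride, O=S(=O)(OS(=O)(=O)C(F)(F)F)C(F)(F)F
Why: Enol triflate formation by O-sulfonylation of the aryl ketone and loss of a C2 proton to a hindered pyridine; no strong base is present, so the ester α-carbon C3 should keep its configuration.

**Step 5**
Reactants: 7 methyl (2R)-6,7-dimethoxy-4-(trifluoromethanesulfonyloxy)-1,2-dihydronaphthalene-2-carboxylate
Product: 8 (3R)-3-(hydroxymethyl)-6,7-dimethoxy-3,4-dihydronaphthalen-1-yl trifluoromethanesulfonate
Conditions: i-Bu2AlH (2.5 equiv), CH2Cl2, −78 °C; aq potassium sodium tartrate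
Reagents that add atoms: none
Why: Ester reduction by an electrophilic aluminium hydride, which enol triflates tolerate at low temperature; once C10 is an alcohol, C3 can no longer epimerise.

**Step 6**
Reactants: 8 (3R)-3-(hydroxymethyl)-6,7-dimethoxy-3,4-dihydronaphthalen-1-yl trifluoromethanesulfonate; 9 (3,4-dimethoxyphenyl)boronic acid
Product: 10 [(2R)-4-(3,4-dimethoxyphenyl)-6,7-dimethoxy-1,2-dihydronaphthalen-2-yl]methanol
Conditions: Pd(PPh3)4 (5 mol %), 2 M aq Na2CO3, DME, 80 °C
Reagents that add atoms: none
Why: Suzuki–Miyaura coupling of an enol triflate (oxidative addition to zerovalent palladium, transmetalation from the boronate, reductive elimination) forms the C1–aryl bond, and the free primary alcohol is tolerated.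

**Step 7**
Reactants: 10 [(2R)-4-(3,4-dimethoxyphenyl)-6,7-dimethoxy-1,2-dihydronaphthalen-2-yl]methanol; 11 (bromomethyl)chlorodimethylsilane
Product: 12 (bromomethyl){[(2R)-4-(3,4-dimethoxyphenyl)-6,7-dimethoxy-1,2-dihydronaphthalen-2-yl]methoxy}dimethylsilane
Conditions: Et3N, DMAP (cat.), CH2Cl2, 0 °C; filtered and used without chromatography
Reagents that add atoms: none
Why: O-Silylation of a primary alcohol by a chlorosilane under amine base leaves the bromomethyl group untouched; the moisture-sensitive ether is carried on directly.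

**Step 8**
Reactants: 12 (bromomethyl){[(2R)-4-(3,4-dimethoxyphenyl)-6,7-dimethoxy-1,2-dihydronaphthalen-2-yl]methoxy}dimethylsilane
Product: 13 cis-fused oxasilinane: (1S,2S,3R)-1-(3,4-dimethoxyphenyl)-6,7-dimethoxytetralin carrying a 2,2-dimethyl-1-oxa-2-silacyclohexane ring across C2–C3 (Si–CH2 on C2, O–CH2 on C3; aryl, C9 and C10 all on one face)
Conditions: Bu3SnH (1.3 equiv, added over 6 h), AIBN (0.2 equiv), benzene (0.01 M), 80 °C
Reagents that add atoms: none
Why: This is a tin-mediated radical chain of the known type, the cyclisation of (bromomethyl)dimethylsilyl ethers of unsaturated alcohols: Bu3Sn• abstracts bromine from 12, the nucleophilic α-silyl radical at C9 adds to C2 of the C1=C2 styrene, and the diaryl-stabilised C1 radical takes hydrogen from Bu3SnH, which carries the chain. The 1,2-oxasilinane ring (C9, Si, O, C10, C3, C2) closes in the 6-exo-trig mode; attack at C2 is preferred over 7-endo attack at C1 because C2 is the less substituted alkene carbon and its attack leaves the more stabilised radical. The C2 stereocentre is controlled by C3 through the tether: in a chair-like transition state with C10 pseudoequatorial the short chain reaches only the face of C2 towards which the C3–C10 bond leans, whereas bonding at the other face would need a dihedral angle above 100° inside the new ring, so C9 is expected cis to C10 (2S). The C1 stereocentre is controlled by the new C2–C9 bond: it stands pseudoaxial, parallel to the half-filled orbital at C1, and the oxasilinane with its SiMe2 group covers that face, so Bu3SnH should deliver hydrogen anti to C9 and leave the aryl group cis to C9 and C10 (1S). The step therefore needs cis ring fusion and anti hydrogen transfer; the first rests on tether length, the second on steric and torsional approach control and is the selectivity at risk, while high dilution and slow addition of Bu3SnH keep the C9 radical from being reduced before it cyclises.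

**Step 9**
Reactants: 13 cis-fused oxasilinane
Product: 14 [(1S,2S,3R)-1-(3,4-dimethoxyphenyl)-6,7-dimethoxy-1,2,3,4-tetrahydronaphthalene-2,3-diyl]dimethanol
Conditions: 30% aq H2O2, KF, KHCO3, THF/MeOH (1:1), 50 °C
Reagents that add atoms: hydrogen peroxide, OO
Why: Tamao oxidation, in which peroxide adds to the fluoride-activated alkoxysilane and C9 migrates from silicon to oxygen, turns C9–Si into C9–OH and frees the C10 hydroxyl without touching a stereocentre.

**Step 10**
Reactants: 14 [(1S,2S,3R)-1-(3,4-dimethoxyphenyl)-6,7-dimethoxy-1,2,3,4-tetrahydronaphthalene-2,3-diyl]dimethanol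
Product: 15 (1S,2S,3R)-1-(3,4-dimethoxyphenyl)-6,7-dimethoxy-2,3-bis(methoxymethyl)-1,2,3,4-tetrahydronaphthalene
Conditions: NaH, MeI, THF/DMF, 0 °C to rt
Reagents that add atoms: iodomethane, CI
Why: Williamson etherification of both primary alkoxides with MeI; the diarylmethine C1–H is far too weakly acidic for NaH, so the all-cis array should be kept.

**Compound list**

1 | 3,4-dimethoxybenzaldehyde | COc1ccc(C=O)cc1OC | starting material
2 | dimethyl succinate | COC(=O)CCC(=O)OC | starting material
3 | methyl 2-(3,4-dimethoxyphenyl)-5-oxooxolane-3-carboxylate (paraconic ester lactone, not isolated) | COC(=O)C1CC(=O)OC1c1ccc(OC)c(OC)c1 | intermediate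
4 | (E)-4-(3,4-dimethoxyphenyl)-3-(methoxycarbonyl)but-3-enoic acid | COC(=O)/C(CC(=O)O)=C/c1ccc(OC)c(OC)c1 | intermediate
5 | (3R)-4-(3,4-dimethoxyphenyl)-3-(methoxycarbonyl)butanoic acid | COC(=O)[C@@H](CC(=O)O)Cc1ccc(OC)c(OC)c1 | intermediate
6 | methyl (2R)-6,7-dimethoxy-4-oxo-1,2,3,4-tetrahydronaphthalene-2-carboxylate | COC(=O)[C@@H]1Cc2cc(OC)c(OC)cc2C(=O)C1 | intermediate
7 | methyl (2R)-6,7-dimethoxy-4-(trifluoromethanesulfonyloxy)-1,2-dihydronaphthalene-2-carboxylate | COC(=O)[C@@H]1Cc2cc(OC)c(OC)cc2C(OS(=O)(=O)C(F)(F)F)=C1 | intermediate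
8 | (3R)-3-(hydroxymethyl)-6,7-dimethoxy-3,4-dihydronaphthalen-1-yl trifluoromethanesulfonate | OC[C@@H]1Cc2cc(OC)c(OC)cc2C(OS(=O)(=O)C(F)(F)F)=C1 | intermediate
9 | (3,4-dimethoxyphenyl)boronic acid | COc1ccc(B(O)O)cc1OC | starting material
10 | [(2R)-4-(3,4-dimethoxyphenyl)-6,7-dimethoxy-1,2-dihydronaphthalen-2-yl]methanol | OC[C@@H]1Cc2cc(OC)c(OC)cc2C(c2ccc(OC)c(OC)c2)=C1 | intermediate
11 | (bromomethyl)chlorodimethylsilane | C[Si](C)(Cl)CBr | starting material
12 | (bromomethyl){[(2R)-4-(3,4-dimethoxyphenyl)-6,7-dimethoxy-1,2-dihydronaphthalen-2-yl]methoxy}dimethylsilane | BrC[Si](C)(C)OC[C@@H]1Cc2cc(OC)c(OC)cc2C(c2ccc(OC)c(OC)c2)=C1 | intermediate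
13 | cis-fused oxasilinane of the (1S,2S,3R)-1-aryl-6,7-dimethoxytetralin (Si–CH2 on C2, O–CH2 on C3, SiMe2) | C[Si]2(C)OC[C@@H]1Cc3cc(OC)c(OC)cc3[C@H](c3ccc(OC)c(OC)c3)[C@@H]1C2 | intermediate
14 | [(1S,2S,3R)-1-(3,4-dimethoxyphenyl)-6,7-dimethoxy-1,2,3,4-tetrahydronaphthalene-2,3-diyl]dimethanol | OC[C@@H]1Cc2cc(OC)c(OC)cc2[C@H](c2ccc(OC)c(OC)c2)[C@@H]1CO | intermediate
15 | (1S,2S,3R)-1-(3,4-dimethoxyphenyl)-6,7-dimethoxy-2,3-bis(methoxymethyl)-1,2,3,4-tetrahydronaphthalene | COC[C@@H]1Cc2cc(OC)c(OC)cc2[C@H](c2ccc(OC)c(OC)c2)[C@@H]1COC | target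

**Step count**

Total steps: 10. Longest linear sequence: 10 steps (from 1 and 2 to 15).

**Steps most likely to fail**

Step 8. The hydrogen transfer to C1 may show poor facial selectivity, or the C9 radical may be reduced before it cyclises. The fallback sets out from 10 and comes back at 14; it brings C9 in as an electrophile and sets C1 and C2 together by hydrogenation. Alcohol 10 would be acetylated (Ac2O, pyridine) to [(2R)-4-(3,4-dimethoxyphenyl)-6,7-dimethoxy-1,2-dihydronaphthalen-2-yl]methyl acetate F1. Vilsmeier–Haack formylation (POCl3, DMF, 0 to 60 °C, then aq NaOAc) at the vinylic C2 of the electron-rich 1,1-diarylalkene should give [(2R)-4-(3,4-dimethoxyphenyl)-3-formyl-6,7-dimethoxy-1,2-dihydronaphthalen-2-yl]methyl acetate F2. LiAlH4 (THF, 0 °C) would reduce the aldehyde and cleave the acetate to give [(2R)-4-(3,4-dimethoxyphenyl)-6,7-dimethoxy-1,2-dihydronaphthalene-2,3-diyl]dimethanol F3. Hydrogenation of the tetrasubstituted C1=C2 bond (H2, Pd/C, EtOAc) is expected from the face opposite C10, which A(1,2) strain with C9 holds pseudoaxial, and should give the all-cis diol 14.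

Step 4. Configuration at C3 may be lost by enolisation of the allylic ester while the enol triflate forms or is handled. The fallback sets out from 6 and comes back at 8; it removes the ester before the alkene is made. Keto ester 6 would be reduced (LiAlH4, THF) to (3R)-3-(hydroxymethyl)-6,7-dimethoxy-1,2,3,4-tetrahydronaphthalen-1-ol F4, a mixture of carbinol epimers. Selective silylation of the primary hydroxyl (TBSCl, imidazole, CH2Cl2, 0 °C) would give (3R)-3-{[tert-butyl(dimethyl)silyl]oxymethyl}-6,7-dimethoxy-1,2,3,4-tetrahydronaphthalen-1-ol F5. Oxidation of the benzylic alcohol (MnO2, CH2Cl2) would give (3R)-3-{[tert-butyl(dimethyl)silyl]oxymethyl}-6,7-dimethoxy-3,4-dihydronaphthalen-1(2H)-one F6, in which C3 is no longer acidic. Enolisation and triflation (KN(SiMe3)2, PhNTf2, THF, −78 °C) would give (3R)-3-{[tert-butyl(dimethyl)silyl]oxymethyl}-6,7-dimethoxy-3,4-dihydronaphthalen-1-yl trifluoromethanesulfonate F7. Acidic desilylation (1% HCl in MeOH, 0 °C), chosen because fluoride can attack the triflate, would give 8.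

Step 2. The enantioselectivity of the hydrogenation may be insufficient. The fallback sets out from 4 and comes back at 5; it replaces asymmetric catalysis by classical resolution. Half ester 4 would be hydrogenated without a chiral ligand (H2, Pd/C, MeOH) to racemic 4-(3,4-dimethoxyphenyl)-3-(methoxycarbonyl)butanoic acid F8. Salt formation with one hand of 1-phenylethylamine (the hand whose salt with the (R)-acid is the less soluble would be used) and recrystallisation should give 1-phenylethylammonium (3R)-4-(3,4-dimethoxyphenyl)-3-(methoxycarbonyl)butanoate F9. Acidification with aq HCl and extraction would give 5.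

**Further compounds**

F1 | step 8 | [(2R)-4-(3,4-dimethoxyphenyl)-6,7-dimethoxy-1,2-dihydronaphthalen-2-yl]methyl acetate | CC(=O)OC[C@@H]1Cc2cc(OC)c(OC)cc2C(c2ccc(OC)c(OC)c2)=C1
F2 | step 8 | [(2R)-4-(3,4-dimethoxyphenyl)-3-formyl-6,7-dimethoxy-1,2-dihydronaphthalen-2-yl]methyl acetate | CC(=O)OC[C@@H]1Cc2cc(OC)c(OC)cc2C(c2ccc(OC)c(OC)c2)=C1C=O
F3 | step 8 | [(2R)-4-(3,4-dimethoxyphenyl)-6,7-dimethoxy-1,2-dihydronaphthalene-2,3-diyl]dimethanol | OC[C@@H]1Cc2cc(OC)c(OC)cc2C(c2ccc(OC)c(OC)c2)=C1CO
F4 | step 4 | (3R)-3-(hydroxymethyl)-6,7-dimethoxy-1,2,3,4-tetrahydronaphthalen-1-ol (carbinol epimers) | OC[C@@H]1Cc2cc(OC)c(OC)cc2C(O)C1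
F5 | step 4 | (3R)-3-{[tert-butyl(dimethyl)silyl]oxymethyl}-6,7-dimethoxy-1,2,3,4-tetrahydronaphthalen-1-ol (carbinol epimers) | CC(C)(C)[Si](C)(C)OC[C@@H]1Cc2cc(OC)c(OC)cc2C(O)C1
F6 | step 4 | (3R)-3-{[tert-butyl(dimethyl)silyl]oxymethyl}-6,7-dimethoxy-3,4-dihydronaphthalen-1(2H)-one | CC(C)(C)[Si](C)(C)OC[C@@H]1Cc2cc(OC)c(OC)cc2C(=O)C1
F7 | step 4 | (3R)-3-{[tert-butyl(dimethyl)silyl]oxymethyl}-6,7-dimethoxy-3,4-dihydronaphthalen-1-yl trifluoromethanesulfonate | CC(C)(C)[Si](C)(C)OC[C@@H]1Cc2cc(OC)c(OC)cc2C(OS(=O)(=O)C(F)(F)F)=C1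
F8 | step 2 | racemic 4-(3,4-dimethoxyphenyl)-3-(methoxycarbonyl)butanoic acid | COC(=O)C(CC(=O)O)Cc1ccc(OC)c(OC)c1
F9 | step 2 | 1-phenylethylammonium (3R)-4-(3,4-dimethoxyphenyl)-3-(methoxycarbonyl)butanoate (one hand of the amine, its stereochemistry not shown) | COC(=O)[C@@H](CC(=O)[O-])Cc1ccc(OC)c(OC)c1.CC([NH3+])c1ccccc1
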